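## Structural features

The target is a 1H-indole: a benzene ring (ring A: C3a, C4, C5, C6, C7, C7a) fused through the C3a–C7a bond to a pyrrole ring (ring B: N1, C2, C3, C3a, C7a), with N1–H and C2–H free. It carries three C–Br bonds: one on C3 of ring B and two on the adjacent carbons C5 and C6 of ring A, which are flanked by C4–H and C7–H. There is no stereocentre. The fragile part is the 3-bromoindole unit, which is electron-rich and sensitive to acid, heat and light, so the C3–Br bond should be made last and cold. The aryl bromides, once in place, must not meet zerovalent palladium or strong reductants. The real difficulty is the vicinal C5/C6 pattern: electrophilic bromination of an indole goes to C3 and then spreads over C2, C5 and C6 without control, so the usual answer is to buy the pattern inside a 3,4-dibromoarene. The key step exploits the fact that C5 and C6 are neighbours, each bears Br, and their outer neighbours C4 and C7 bear H. This is exactly the pattern left when the bromine-bearing termini of two bromoethynyl arms, held on the adjacent carbons C3a and C7a, are joined in a Bergman cycloaromatization.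

## Logic of the disconnections

12 to 11: the C3–Br bond is cut first because it is the labile bond and would not survive the thermal key step. The gain is a robust precursor. The demand is a single, mild monobromination at the most nucleophilic carbon of 11.

11 to 10 to 8: retrosynthetically a carboxyl group is added at C2 (forward: the C2–CO2H bond is cut), then the N1–S bond and the ester O–CH3 are restored. The carboxyl carbon is the residue of the commercial pyrrole 1, and the N-sulfonyl group is what keeps the pyrrole electron-poor through the earlier steps. The demand is one basic hydrolysis that removes ester and sulfonyl together, and a protodecarboxylation that spares the aryl C–Br bonds.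

8 to 6 (key disconnection): the C5–C6 bond and the C4–H and C7–H bonds are cut, opening ring A to a pyrrole that carries two bromoethynyl arms on adjacent carbons. In one sentence, ring A of the indole is made by Bergman cycloaromatization of 6. The gain is that a bicyclic, regiodefined vicinal dibromide becomes a monocyclic pyrrole with two identical arms, and the positions of both bromines are fixed by constitution. The demand is a thermal cyclization through diradical 7 in the presence of a hydrogen-atom donor, with terminal C–Br bonds that survive the heat.

6 to 5: the two C(sp)–Br bonds are cut back to C(sp)–Si bonds, because a bromoalkyne cannot be carried through a palladium coupling while a silylalkyne can. The demand is ipso-bromodesilylation without bromination of the remaining pyrrole C–H.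

5 to 2 and 3: the two C(sp2)–C(sp) bonds at the adjacent pyrrole carbons are cut. Both arms then come from one commercial alkyne, 3, and one vicinal dibromide, 2. The demand is a double cross-coupling on neighbouring positions, passing through the mono-coupled bromide 4.

2 to 1: the N–S bond is cut, leading to commercial 1. The sulfonyl group chosen has a methyl group rather than an aryl ring, so that the C7 radical of the key step has no arene to attack.

## Other disconnections considered

Alternative 1: the first idea is to cut C3–Br and then ring B (N1–C2 and C2–C3) in the Leimgruber–Batcho manner.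
- Forward: 1,2-dibromo-4-methyl-5-nitrobenzene A1 is condensed with a formamide acetal to the enamine (E)-2-(4,5-dibromo-2-nitrophenyl)-N,N-dimethylethen-1-amine A2. Reductive cyclization of A2 gives 11, which is brominated as in step 7.
- Assessment: this is shorter and reliable. It is set aside because its one-sentence description is the default route. The key step also does nothing about the vicinal dibromide, whose regiochemistry is inherited from nitration of a dibromotoluene that can give isomers. The nitro reduction must further be chosen to avoid hydrogenolysis of C–Br.

Alternative 2: cut C4–C3a and C7–C7a, making ring A by a Diels–Alder reaction with loss of SO2.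
- Forward: 3,4-dibromothiophene 1,1-dioxide A3 reacts as an electron-poor diene with the enecarbamate tert-butyl 2,3-dihydro-1H-pyrrole-1-carboxylate A4. Cheletropic loss of SO2 and dehydrogenation of the cyclohexadiene give tert-butyl 5,6-dibromoindoline-1-carboxylate A5.
- Assessment: the symmetrical diene fixes the bromine positions, which is a real merit. However, a thiophene dioxide with free 2,5-positions is prone to self-dimerization. A5 is also still one dehydrogenation and one deprotection away from 11, so there is no step gain, whereas the chosen key step delivers ring A already aromatic.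

Alternative 3: cut C3a–C7a, C4–C5 and C6–C7 in a [2+2+2] cyclotrimerization.
- Forward: the ynamide diyne N-(but-3-yn-1-yl)-N-ethynyl-4-methylbenzenesulfonamide A6 is co-cyclized with bis(trimethylsilyl)acetylene A7 under CpCo(CO)2 to give 1-[(4-methylphenyl)sulfonyl]-5,6-bis(trimethylsilyl)indoline A8. Two ipso-bromodesilylations, desulfonylation, dehydrogenation and C3 bromination would follow.
- Assessment: it closes both rings at once, but the bromines are not carried by the key step. A7 is a sluggish partner against self-trimerization of A6. The ynamide synthesis and the later redox and deprotection steps make it longer than the chosen plan.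

Key step: step 4

Assumption: 1 and 3 are taken as commercial; 1,4-cyclohexadiene serves only as hydrogen-atom donor.

## Steps

Step 1
Reactants: 1 methyl 4,5-dibromo-1H-pyrrole-2-carboxylate
Product: 2 methyl 4,5-dibromo-1-(methylsulfonyl)-1H-pyrrole-2-carboxylate
Conditions: NaH, THF, 0 °C; then MsCl, 0 °C to rt
Reagents that add atoms: methanesulfonyl chloride, CS(=O)(=O)Cl
Why: N-sulfonylation of the pyrrolide anion; the sulfonyl and ester groups make the ring electron-poor, which should help oxidative addition in step 2 and suppress ring bromination in step 3.

Step 2
Reactants: 2 methyl 4,5-dibromo-1-(methylsulfonyl)-1H-pyrrole-2-carboxylate; 3 ethynyltrimethylsilane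
Product: 5 methyl 1-(methylsulfonyl)-4,5-bis[(trimethylsilyl)ethynyl]-1H-pyrrole-2-carboxylate, via 5-alkynyl-4-bromopyrrole 4 (not isolated)
Conditions: 3 (3 equiv), PdCl2(PPh3)2 (5 mol%), CuI (10 mol%), Et3N, DMF, 70 °C, sealed tube
Reagents that add atoms: ethynyltrimethylsilane (3), C#C[Si](C)(C)C
Why: Double Sonogashira coupling; oxidative addition of zerovalent palladium is expected first at the C5–Br bond next to nitrogen and then at the C4–Br bond of 4, which the new alkynyl group and the ester activate; excess 3 in a closed vessel offsets its volatility.

Step 3
Reactants: 5 methyl 1-(methylsulfonyl)-4,5-bis[(trimethylsilyl)ethynyl]-1H-pyrrole-2-carboxylate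
Product: 6 methyl 4,5-bis(bromoethynyl)-1-(methylsulfonyl)-1H-pyrrole-2-carboxylate
Conditions: NBS (2.4 equiv), AgNO3 (20 mol%), acetone, rt, dark
Reagents that add atoms: N-bromosuccinimide, O=C1CCC(=O)N1Br
Why: Silver-catalysed ipso-bromodesilylation of alkynylsilanes; a silver acetylide formed by C–Si cleavage is brominated by NBS, and the one remaining pyrrole C–H, deactivated by sulfonyl, ester and two alkynes, should not compete; 6 should be kept in solution and away from light.

Step 4
Reactants: 6 methyl 4,5-bis(bromoethynyl)-1-(methylsulfonyl)-1H-pyrrole-2-carboxylate
Product: 8 methyl 5,6-dibromo-1-(methylsulfonyl)-1H-indole-2-carboxylate, via 4,7-didehydroindole diradical 7 (not isolated)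
Conditions: 1,4-cyclohexadiene (50 equiv), PhCl (0.01 M), degassed, sealed tube, 200 °C
Reagents that add atoms: none
Why: On heating, the (Z)-hex-3-ene-1,5-diyne unit of 6, whose ene is the pyrrole C4=C5 bond, should undergo Bergman cycloaromatization: the two bromine-bearing alkyne termini join to form the future C5–C6 bond and give the 1,4-didehydroarene diradical 7, whose σ-radicals at C4 and C7 each take a hydrogen atom from 1,4-cyclohexadiene to give 8 and benzene. The closest known reaction type is the thermal Bergman cyclization of 1,2-bis(bromoethynyl)arenes to 2,3-dibromoacenes with the same donor, together with the cyclization of dialkynyl five-membered heteroarenes such as dialkynylthiophenes to their benzo-fused congeners. Ring A, six-membered, is closed in the C1–C6 mode of the enediyne with both alkynes endo, forming one σ-bond and losing no atoms; the C1–C5 fulvene mode is not expected for small termini such as bromine that do not stabilise a radical. No stereocentre is formed. Regiochemistry is fixed by constitution: the carbons that bond are the ones that carry bromine, so bromine can only end on C5 and C6 and hydrogen on C4 and C7. The step needs hydrogen-atom transfer to outrun ring reopening, radical oligomerization and C–Br homolysis, which the large excess of donor and high dilution should secure. The N-methylsulfonyl group offers no aryl ring for ipso attack by the C7 radical, and a hydrogen shift from its methyl group would lead to the same product after hydrogen transfer. A temperature somewhat above that used for benzo-fused cases is planned because the five-membered ene holds the alkyne termini farther apart.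

Step 5
Reactants: 8 methyl 5,6-dibromo-1-(methylsulfonyl)-1H-indole-2-carboxylate
Product: 10 5,6-dibromo-1H-indole-2-carboxylic acid, via sodium carboxylate 9 (not isolated)
Conditions: NaOH (10 equiv), MeOH/THF/H2O, 70 °C; then aq. HCl to pH 2
Reagents that add atoms: sodium hydroxide, [Na+].[OH-]
Why: Saponification of the methyl ester and hydroxide-induced cleavage of the N–S bond of the N-sulfonylindole, whose indolide is a good leaving group, occur in one operation; acidification of 9 should precipitate 10, and aryl bromides are inert to these conditions.

Step 6
Reactants: 10 5,6-dibromo-1H-indole-2-carboxylic acid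
Product: 11 5,6-dibromo-1H-indole
Conditions: Ag2CO3 (10 mol%), AcOH (5 mol%), DMSO, 120 °C
Reagents that add atoms: none
Why: Silver-catalysed protodecarboxylation of a heteroaromatic 2-carboxylic acid: the silver carboxylate loses CO2 to a 2-indolylsilver species that acetic acid protonates; the conditions are mild enough that the aryl C–Br bonds should be untouched.

Step 7
Reactants: 11 5,6-dibromo-1H-indole
Product: 12 3,5,6-tribromo-1H-indole
Conditions: NBS (1.0 equiv), DMF, 0 °C, dark
Reagents that add atoms: N-bromosuccinimide, O=C1CCC(=O)N1Br
Why: Electrophilic aromatic substitution at C3, the most nucleophilic position of an indole; one equivalent at 0 °C should stop at monobromination because ring A is deactivated by two bromines, and the sensitive product should be kept cold and in the dark.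

## Compound list

1 | methyl 4,5-dibromo-1H-pyrrole-2-carboxylate | COC(=O)c1cc(Br)c(Br)[nH]1 | starting material
2 | methyl 4,5-dibromo-1-(methylsulfonyl)-1H-pyrrole-2-carboxylate | COC(=O)c1cc(Br)c(Br)n1S(C)(=O)=O | intermediate
3 | ethynyltrimethylsilane | C#C[Si](C)(C)C | starting material
4 | methyl 4-bromo-1-(methylsulfonyl)-5-[(trimethylsilyl)ethynyl]-1H-pyrrole-2-carboxylate | COC(=O)c1cc(Br)c(C#C[Si](C)(C)C)n1S(C)(=O)=O | intermediate
5 | methyl 1-(methylsulfonyl)-4,5-bis[(trimethylsilyl)ethynyl]-1H-pyrrole-2-carboxylate | COC(=O)c1cc(C#C[Si](C)(C)C)c(C#C[Si](C)(C)C)n1S(C)(=O)=O | intermediate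
6 | methyl 4,5-bis(bromoethynyl)-1-(methylsulfonyl)-1H-pyrrole-2-carboxylate | COC(=O)c1cc(C#CBr)c(C#CBr)n1S(C)(=O)=O | intermediate
7 | methyl 5,6-dibromo-1-(methylsulfonyl)-4,7-didehydro-1H-indole-2-carboxylate (C4,C7 σ,σ-diradical) | COC(=O)c1cc2[c]c(Br)c(Br)[c]c2n1S(C)(=O)=O | intermediate
8 | methyl 5,6-dibromo-1-(methylsulfonyl)-1H-indole-2-carboxylate | COC(=O)c1cc2cc(Br)c(Br)cc2n1S(C)(=O)=O | intermediate
9 | sodium 5,6-dibromo-1H-indole-2-carboxylate | [Na+].[O-]C(=O)c1cc2cc(Br)c(Br)cc2[nH]1 | intermediate
10 | 5,6-dibromo-1H-indole-2-carboxylic acid | OC(=O)c1cc2cc(Br)c(Br)cc2[nH]1 | intermediate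
11 | 5,6-dibromo-1H-indole | Brc1cc2cc[nH]c2cc1Br | intermediate
12 | 3,5,6-tribromo-1H-indole | Brc1cc2[nH]cc(Br)c2cc1Br | target

## Step count and least certain steps

Total step count: 7. Longest linear sequence: 7 steps (1 to 12); 3 enters at step 2.

Step 4 (key step). The cyclization may be outrun by radical oligomerization of the bromoalkynes or by homolytic loss of bromine, because the five-membered ene raises the barrier and forces a high temperature. Reopening of the diradical may also be faster than hydrogen transfer. The fallback gives up the construction of ring A and builds ring B on a dibromoarene instead; it sets out from 3 and comes back at 11.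
- Iodination of 3,4-dibromoaniline F1 (ICl, AcOH, rt) at the free ortho position remote from bromine gives 4,5-dibromo-2-iodoaniline F2.
- Sonogashira coupling of F2 with 3 (PdCl2(PPh3)2, CuI, Et3N, rt), selective for the C–I bond, gives 4,5-dibromo-2-[(trimethylsilyl)ethynyl]aniline F3.
- TBAF in THF at reflux removes silicon and closes ring B by 5-endo-dig attack of the aniline nitrogen to give 11, which continues with step 7.

Step 2. The second coupling at the hindered C4–Br bond of 4 may stall, with protodebromination and oxidative homocoupling of the alkyne taking over. The fallback makes the triple bonds by olefination and elimination instead of cross-coupling of an alkyne; it sets out from 2, comes back at 6, and also bypasses step 3.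
- Suzuki–Miyaura coupling of 2 with potassium vinyltrifluoroborate (PdCl2(dppf), Cs2CO3, THF/H2O, 80 °C) gives methyl 4,5-diethenyl-1-(methylsulfonyl)-1H-pyrrole-2-carboxylate F4.
- Lemieux–Johnson cleavage (OsO4 cat., NaIO4, 2,6-lutidine, dioxane/H2O) gives methyl 4,5-diformyl-1-(methylsulfonyl)-1H-pyrrole-2-carboxylate F5.
- Ramirez olefination (CBr4, PPh3, CH2Cl2, 0 °C) gives methyl 4,5-bis(2,2-dibromoethenyl)-1-(methylsulfonyl)-1H-pyrrole-2-carboxylate F6.
- Dehydrobromination (DBU, DMSO, rt) gives 6.

Step 3. Electrophilic addition of bromine across the triple bonds, or incomplete C–Si cleavage at the alkyne crowded by the N-sulfonyl group, may lower the conversion. The fallback separates C–Si cleavage from C–Br formation and brominates the acetylide under base without silver; it sets out from 5 and comes back at 6.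
- TBAF buffered with AcOH (THF, 0 °C) gives methyl 4,5-diethynyl-1-(methylsulfonyl)-1H-pyrrole-2-carboxylate F7.
- NBS and DBU in MeCN at rt convert the terminal alkynes of F7 to the bromoalkynes of 6.

Step 6. Loss of CO2 may be incomplete, or silver- and heat-induced protodebromination may erode the aryl bromides. The fallback removes the C2 carbon as carbon monoxide instead of CO2; it sets out from 8 and comes back at 11.
- DIBAL-H (CH2Cl2, −78 °C) gives [5,6-dibromo-1-(methylsulfonyl)-1H-indol-2-yl]methanol F8.
- MnO2 (CH2Cl2, rt) gives 5,6-dibromo-1-(methylsulfonyl)-1H-indole-2-carbaldehyde F9.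
- Tsuji–Wilkinson decarbonylation with RhCl(PPh3)3 (1 equiv, toluene, reflux) gives 5,6-dibromo-1-(methylsulfonyl)-1H-indole F10.
- NaOH in MeOH/THF at 60 °C cleaves the N–S bond to give 11.

## Further compounds

F1 | step 4 | 3,4-dibromoaniline | Nc1ccc(Br)c(Br)c1
F2 | step 4 | 4,5-dibromo-2-iodoaniline | Nc1cc(Br)c(Br)cc1I
F3 | step 4 | 4,5-dibromo-2-[(trimethylsilyl)ethynyl]aniline | C[Si](C)(C)C#Cc1cc(Br)c(Br)cc1N
F4 | step 2 | methyl 4,5-diethenyl-1-(methylsulfonyl)-1H-pyrrole-2-carboxylate | COC(=O)c1cc(C=C)c(C=C)n1S(C)(=O)=O
F5 | step 2 | methyl 4,5-diformyl-1-(methylsulfonyl)-1H-pyrrole-2-carboxylate | COC(=O)c1cc(C=O)c(C=O)n1S(C)(=O)=O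
F6 | step 2 | methyl 4,5-bis(2,2-dibromoethenyl)-1-(methylsulfonyl)-1H-pyrrole-2-carboxylate | COC(=O)c1cc(C=C(Br)Br)c(C=C(Br)Br)n1S(C)(=O)=O
F7 | step 3 | methyl 4,5-diethynyl-1-(methylsulfonyl)-1H-pyrrole-2-carboxylate | COC(=O)c1cc(C#C)c(C#C)n1S(C)(=O)=O
F8 | step 6 | [5,6-dibromo-1-(methylsulfonyl)-1H-indol-2-yl]methanol | OCc1cc2cc(Br)c(Br)cc2n1S(C)(=O)=O
F9 | step 6 | 5,6-dibromo-1-(methylsulfonyl)-1H-indole-2-carbaldehyde | O=Cc1cc2cc(Br)c(Br)cc2n1S(C)(=O)=O
F10 | step 6 | 5,6-dibromo-1-(methylsulfonyl)-1H-indole | CS(=O)(=O)n1ccc2cc(Br)c(Br)cc21
A1 | alternative 1 | 1,2-dibromo-4-methyl-5-nitrobenzene | Cc1cc(Br)c(Br)cc1[N+](=O)[O-]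
A2 | alternative 1 | (E)-2-(4,5-dibromo-2-nitrophenyl)-N,N-dimethylethen-1-amine | CN(C)/C=C/c1cc(Br)c(Br)cc1[N+](=O)[O-]
A3 | alternative 2 | 3,4-dibromothiophene 1,1-dioxide | O=S1(=O)C=C(Br)C(Br)=C1
A4 | alternative 2 | tert-butyl 2,3-dihydro-1H-pyrrole-1-carboxylate | CC(C)(C)OC(=O)N1CCC=C1
A5 | alternative 2 | tert-butyl 5,6-dibromoindoline-1-carboxylate | CC(C)(C)OC(=O)N1CCc2cc(Br)c(Br)cc21
A6 | alternative 3 | N-(but-3-yn-1-yl)-N-ethynyl-4-methylbenzenesulfonamide | C#CCCN(C#C)S(=O)(=O)c1ccc(C)cc1
A7 | alternative 3 | bis(trimethylsilyl)acetylene | C[Si](C)(C)C#C[Si](C)(C)C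
A8 | alternative 3 | 1-[(4-methylphenyl)sulfonyl]-5,6-bis(trimethylsilyl)indoline | Cc1ccc(cc1)S(=O)(=O)N1CCc2cc([Si](C)(C)C)c([Si](C)(C)C)cc21
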